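**Retrosynthetic overview**

1. Target ⇐ C1 alcohol (acetylation) ⇐ C1 ketone (hydride from the face opposite the angular methyl).
2. C1 ketone ⇐ acyclic 2‑silyloxy‑1,3‑diene tethered to a (Z)‑2‑methyl‑2‑enoate: one intramolecular Diels–Alder reaction makes bonds C10–C5 and C3–C4, so rings A and B close together, and C9 controls C10, C5 and C4.
3. Silyloxydiene ⇐ methyl alkyl ketene + vinylmagnesium bromide, then O‑silylation; ketene ⇐ α‑methyl acid.
4. Acid ⇐ enantioselective boron ester‑enolate Claisen rearrangement of an achiral allyl propanoate (sets C9, creates the C8 methylidene).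
5. Allyl propanoate ⇐ propargyl alcohol + acetal Grignard reagent + dienyl bromide (carbomagnesiation/allylation), acylation, Still–Gennari olefination.

Atom labels C1–C20 are the labdane positions of the target (C17 = exocyclic CH2, C19 = ester carbon, C20 = angular methyl).

Assumption: the (4R,5R)‑bromoborane controller is taken to give the (2S,3S)‑acid 15; if it gives the mirror image, the (4S,5S)‑controller is used and nothing else changes.

**Route**

Step 1
Reactants: 1 (2E)-3-methylpent-2-en-4-yn-1-ol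
Product: 2 (2E)-3-methylpenta-2,4-dien-1-ol
Conditions: H2 (1 atm), Pd/CaCO3 poisoned with Pb(OAc)2, quinoline, EtOAc, 0 °C, stopped after 1 equiv H2
Reagents that add atoms: none
Why: Lindlar semi-hydrogenation stops the terminal alkyne at the vinyl group and leaves the E-trisubstituted alkene untouched, so the side-chain diene geometry comes from the starting material.

Step 2
Reactants: 2 (2E)-3-methylpenta-2,4-dien-1-ol; 3 phosphorus tribromide
Product: 4 (3E)-5-bromo-3-methylpenta-1,3-diene
Conditions: PBr3 (0.4 equiv), pyridine (cat.), Et2O, −20 °C; used cold and at once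
Reagents that add atoms: phosphorus tribromide, BrP(Br)Br
Why: Bromination of a primary allylic alcohol through its phosphite ester (SN2 displacement by bromide) at low temperature keeps the E geometry.

Step 3
Reactants: 5 prop-2-yn-1-ol; 6 [2-(1,3-dioxolan-2-yl)ethyl]magnesium bromide; 4 (3E)-5-bromo-3-methylpenta-1,3-diene
Product: 8 (2Z,5E)-2-[2-(1,3-dioxolan-2-yl)ethyl]-6-methylocta-2,5,7-trien-1-ol, via vinylmagnesium alkoxide 7 (not isolated)
Conditions: 6 (2.2 equiv), CuI (10 mol %), THF–Et2O, −10 °C to rt; then 4 (1.3 equiv), −30 to 0 °C; H2O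
Reagents that add atoms: [2-(1,3-dioxolan-2-yl)ethyl]magnesium bromide, Br[Mg]CCC1OCCO1; (3E)-5-bromo-3-methylpenta-1,3-diene, C=C/C(C)=C/CBr
Why: Copper-catalysed anti-carbomagnesiation of propargyl alcohol (Duboudin–Jousseaume reaction) puts the alkyl group on the internal carbon and gives a chelated (Z)-vinylmagnesium alkoxide, which is allylated by 4 with retention, so the C8=C9 alkene forms as one isomer (C17 cis to C11).

Step 4
Reactants: 8 (2Z,5E)-2-[2-(1,3-dioxolan-2-yl)ethyl]-6-methylocta-2,5,7-trien-1-ol; 9 propanoyl chloride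
Product: 11 (2Z,5E)-6-methyl-2-(3-oxopropyl)octa-2,5,7-trien-1-yl propanoate, via propanoate acetal 10 (not isolated)
Conditions: 9, pyridine, DMAP (cat.), CH2Cl2, 0 °C; then 2 M aq. HCl–THF, rt
Reagents that add atoms: propanoyl chloride, CCC(Cl)=O; water, O
Why: O-acylation of the primary allylic alcohol followed by acid hydrolysis of the dioxolane (acetal hydrolysis), conditions under which the allylic ester and the alkenes are stable.

Step 5
Reactants: 11 (2Z,5E)-6-methyl-2-(3-oxopropyl)octa-2,5,7-trien-1-yl propanoate; 12 methyl 2-[bis(2,2,2-trifluoroethoxy)phosphoryl]propanoate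
Product: 13 methyl (2Z,6Z,9E)-2,10-dimethyl-6-[(propanoyloxy)methyl]dodeca-2,6,9,11-tetraenoate
Conditions: 12 (1.1 equiv), KN(SiMe3)2 (1.05 equiv), 18-crown-6, THF, −78 °C; then 11
Reagents that add atoms: methyl 2-[bis(2,2,2-trifluoroethoxy)phosphoryl]propanoate, COC(=O)C(C)P(=O)(OCC(F)(F)F)OCC(F)(F)F
Why: Still–Gennari variant of the Horner–Wadsworth–Emmons olefination, whose fast, irreversible elimination gives the (Z)-2-methyl-2-enoate needed to place the ester cis to C20 later.

Step 6
Reactants: 13 methyl (2Z,6Z,9E)-2,10-dimethyl-6-[(propanoyloxy)methyl]dodeca-2,6,9,11-tetraenoate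
Product: 15 (2S,3S,5E)-3-[(5Z)-7-methoxy-6-methyl-7-oxohepta-1,5-dien-2-yl]-2,6-dimethylocta-5,7-dienoic acid, via boron ketene acetal 14 (not isolated)
Conditions: (4R,5R)-2-bromo-4,5-diphenyl-1,3-bis{[3,5-bis(trifluoromethyl)phenyl]sulfonyl}-1,3,2-diazaborolidine (1.2 equiv), Et3N, toluene–hexane, −78 °C, then −20 °C, several days; H2O work-up (bis-sulfonamide recovered)
Reagents that add atoms: none
Why: Enantioselective boron ester-enolate Claisen rearrangement ([3,3], Ireland–Claisen type) through a chair transition state in which the chiral diazaborolidine fixes the enolate face; the new C10–C9 bond sets C9, the former CH2–O carbon becomes the C8=CH2 group, and the C10 configuration does not matter because C10 becomes sp2 in step 7.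

Step 7
Reactants: 15 (2S,3S)-acid; 16 ethenylmagnesium bromide; 17 tert-butyldimethylsilyl trifluoromethanesulfonate
Product: 21 methyl (2Z,7R,8Z)-9-{[tert-butyl(dimethyl)silyl]oxy}-2,8-dimethyl-6-methylidene-7-[(2E)-3-methylpenta-2,4-dien-1-yl]undeca-2,8,10-trienoate, via acid chloride 18 (not isolated), via ketene 19 (not isolated), via magnesium dienolate 20 (not isolated)
Conditions: 1-chloro-N,N,2-trimethylprop-1-en-1-amine, CH2Cl2, 0 °C; Et3N, Et2O, rt, filtered under Ar; 16 (1.05 equiv), THF, −78 °C; 17, −78 to 0 °C; filtration through basic alumina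
Reagents that add atoms: ethenylmagnesium bromide, C=C[Mg]Br; tert-butyldimethylsilyl trifluoromethanesulfonate, CC(C)(C)[Si](C)(C)OS(=O)(=O)C(F)(F)F
Why: The chloroenamine gives the acid chloride without HCl, Et3N dehydrochlorinates it to the methyl alkyl ketene, and the Grignard reagent adds to the ketene carbonyl in the plane of the substituents from the side of the small methyl group (organometallic addition to a ketene), so O-silylation gives the (Z)-silyl dienol ether with the tether trans to the vinyl group and no free vinyl ketone, which would cycloadd to the side-chain diene, is ever formed.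

Step 8
Reactants: 21 silyl dienol ether
Product: 23 methyl (1R,4aS,5R,8aS)-1,4a-dimethyl-6-methylidene-5-[(2E)-3-methylpenta-2,4-dien-1-yl]-4-oxodecahydronaphthalene-1-carboxylate, via bicyclic silyl enol ether 22 (not isolated)
Conditions: toluene (0.01 M), BHT, 180 °C, sealed tube; then Bu4NF, AcOH, THF, 0 °C
Reagents that add atoms: none
Why: Intramolecular Diels–Alder reaction of a 2-silyloxydiene with the tethered (Z)-2-methyl-2-enoate (electron-rich C10 bonds to the β-carbon C5), in which the C9–H bond eclipses the C10=C1 bond next to the OTBS group to avoid A(1,3) strain, so the dienophile adds anti to the C9 side chain through a chair-like tether with the ester exo (the usual preference of 2-methyl-substituted dienophiles), which closes rings A and B as the trans-fused decalin and sets C10, C5 and C4 (ester cis to C20 because the enoate is Z) before fluoride cleaves the silyl enol ether to the C1 ketone.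

Step 9
Reactants: 23 C1 ketone
Product: 24 methyl (1R,4S,4aS,5R,8aS)-4-hydroxy-1,4a-dimethyl-6-methylidene-5-[(2E)-3-methylpenta-2,4-dien-1-yl]decahydronaphthalene-1-carboxylate
Conditions: NaBH4, MeOH–THF, −20 to 0 °C
Reagents that add atoms: none
Why: Hydride adds to the C1 ketone axially from the face opposite the axial angular methyl group (steric approach control in a cyclohexanone reduction), which gives the equatorial alcohol cis to C20, and the hindered methyl ester is not reduced.

Step 10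
Reactants: 24 C1 alcohol; 25 acetic anhydride
Product: 26 methyl (1R,4S,4aS,5R,8aS)-4-(acetyloxy)-1,4a-dimethyl-6-methylidene-5-[(2E)-3-methylpenta-2,4-dien-1-yl]decahydronaphthalene-1-carboxylate (CNP0235031.1)
Conditions: 25, pyridine, DMAP (cat.), CH2Cl2, rt
Reagents that add atoms: acetic anhydride, CC(=O)OC(C)=O
Why: DMAP-catalysed acetylation (nucleophilic acyl transfer) of the secondary alcohol touches no stereocentre and gives the target.

**Compound list**

1 | (2E)-3-methylpent-2-en-4-yn-1-ol | C#C/C(C)=C/CO | starting material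
2 | (2E)-3-methylpenta-2,4-dien-1-ol | C=C/C(C)=C/CO | intermediate
3 | phosphorus tribromide | BrP(Br)Br | starting material
4 | (3E)-5-bromo-3-methylpenta-1,3-diene | C=C/C(C)=C/CBr | intermediate
5 | prop-2-yn-1-ol | C#CCO | starting material
6 | [2-(1,3-dioxolan-2-yl)ethyl]magnesium bromide | Br[Mg]CCC1OCCO1 | starting material
7 | bromomagnesium (2Z)-3-(bromomagnesio)-2-[2-(1,3-dioxolan-2-yl)ethyl]prop-2-en-1-olate | Br[Mg]/C=C(\CO[Mg]Br)CCC1OCCO1 | intermediate
8 | (2Z,5E)-2-[2-(1,3-dioxolan-2-yl)ethyl]-6-methylocta-2,5,7-trien-1-ol | OC/C(CCC1OCCO1)=C\C/C=C(C)/C=C | intermediate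
9 | propanoyl chloride | CCC(Cl)=O | starting material
10 | (2Z,5E)-2-[2-(1,3-dioxolan-2-yl)ethyl]-6-methylocta-2,5,7-trien-1-yl propanoate | CCC(=O)OC/C(CCC1OCCO1)=C\C/C=C(C)/C=C | intermediate
11 | (2Z,5E)-6-methyl-2-(3-oxopropyl)octa-2,5,7-trien-1-yl propanoate | CCC(=O)OC/C(CCC=O)=C\C/C=C(C)/C=C | intermediate
12 | methyl 2-[bis(2,2,2-trifluoroethoxy)phosphoryl]propanoate | COC(=O)C(C)P(=O)(OCC(F)(F)F)OCC(F)(F)F | starting material
13 | methyl (2Z,6Z,9E)-2,10-dimethyl-6-[(propanoyloxy)methyl]dodeca-2,6,9,11-tetraenoate | CCC(=O)OC/C(CC/C=C(/C)C(=O)OC)=C\C/C=C(C)/C=C | intermediate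
14 | boron ketene acetal of 13 (methyl cis to the allyloxy oxygen) bearing the (4R,5R)-4,5-diphenyl-1,3-bis{[3,5-bis(trifluoromethyl)phenyl]sulfonyl}-1,3,2-diazaborolidin-2-yl group on oxygen | C/C=C(/OB1N(S(=O)(=O)c2cc(cc(c2)C(F)(F)F)C(F)(F)F)[C@H](c2ccccc2)[C@@H](c2ccccc2)N1S(=O)(=O)c1cc(cc(c1)C(F)(F)F)C(F)(F)F)OC/C(CC/C=C(/C)C(=O)OC)=C\C/C=C(C)/C=C | intermediate
15 | (2S,3S,5E)-3-[(5Z)-7-methoxy-6-methyl-7-oxohepta-1,5-dien-2-yl]-2,6-dimethylocta-5,7-dienoic acid | C=C/C(C)=C/C[C@@H]([C@H](C)C(=O)O)C(=C)CC/C=C(/C)C(=O)OC | intermediate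
16 | ethenylmagnesium bromide | C=C[Mg]Br | starting material
17 | tert-butyldimethylsilyl trifluoromethanesulfonate | CC(C)(C)[Si](C)(C)OS(=O)(=O)C(F)(F)F | starting material
18 | (2S,3S,5E)-3-[(5Z)-7-methoxy-6-methyl-7-oxohepta-1,5-dien-2-yl]-2,6-dimethylocta-5,7-dienoyl chloride | C=C/C(C)=C/C[C@@H]([C@H](C)C(Cl)=O)C(=C)CC/C=C(/C)C(=O)OC | intermediate
19 | methyl (2Z,7R)-2,8-dimethyl-6-methylidene-7-[(2E)-3-methylpenta-2,4-dien-1-yl]-9-oxonona-2,8-dienoate (ketene) | C=C/C(C)=C/C[C@@H](C(C)=C=O)C(=C)CC/C=C(/C)C(=O)OC | intermediate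
20 | methyl (2Z,7R,8Z)-9-[(bromomagnesio)oxy]-2,8-dimethyl-6-methylidene-7-[(2E)-3-methylpenta-2,4-dien-1-yl]undeca-2,8,10-trienoate | C=C/C(C)=C/C[C@@H](C(\C)=C(/O[Mg]Br)C=C)C(=C)CC/C=C(/C)C(=O)OC | intermediate
21 | methyl (2Z,7R,8Z)-9-{[tert-butyl(dimethyl)silyl]oxy}-2,8-dimethyl-6-methylidene-7-[(2E)-3-methylpenta-2,4-dien-1-yl]undeca-2,8,10-trienoate | C=C/C(C)=C/C[C@@H](C(\C)=C(/O[Si](C)(C)C(C)(C)C)C=C)C(=C)CC/C=C(/C)C(=O)OC | intermediate
22 | methyl (1R,4aS,5R,8aS)-4-{[tert-butyl(dimethyl)silyl]oxy}-1,4a-dimethyl-6-methylidene-5-[(2E)-3-methylpenta-2,4-dien-1-yl]-1,2,4a,5,6,7,8,8a-octahydronaphthalene-1-carboxylate | C=C/C(C)=C/C[C@@H]1C(=C)CC[C@H]2[C@@]1(C)C(O[Si](C)(C)C(C)(C)C)=CC[C@@]2(C)C(=O)OC | intermediate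
23 | methyl (1R,4aS,5R,8aS)-1,4a-dimethyl-6-methylidene-5-[(2E)-3-methylpenta-2,4-dien-1-yl]-4-oxodecahydronaphthalene-1-carboxylate | C=C/C(C)=C/C[C@@H]1C(=C)CC[C@H]2[C@@]1(C)C(=O)CC[C@@]2(C)C(=O)OC | intermediate
24 | methyl (1R,4S,4aS,5R,8aS)-4-hydroxy-1,4a-dimethyl-6-methylidene-5-[(2E)-3-methylpenta-2,4-dien-1-yl]decahydronaphthalene-1-carboxylate | C=C/C(C)=C/C[C@@H]1C(=C)CC[C@H]2[C@@]1(C)[C@@H](O)CC[C@@]2(C)C(=O)OC | intermediate
25 | acetic anhydride | CC(=O)OC(C)=O | starting material
26 | methyl (1R,4S,4aS,5R,8aS)-4-(acetyloxy)-1,4a-dimethyl-6-methylidene-5-[(2E)-3-methylpenta-2,4-dien-1-yl]decahydronaphthalene-1-carboxylate | C=C/C(C)=C/C[C@@H]1C(=C)CC[C@H]2[C@@]1(C)[C@@H](OC(C)=O)CC[C@@]2(C)C(=O)OC | target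

**Step count and risks**

Total step count: 10. Longest linear sequence: 10 steps (1 → 2 → 4 → 8 → 11 → 13 → 15 → 21 → 23 → 24 → 26); counted from propargyl alcohol 5 the main line is 8 steps.

Most likely to fail, first: step 8. The ester-exo, trans-fused transition state may lose to the ester-endo, cis-fused one, and the diene, which carries a methyl group on the inside of its reacting terminus, may be slow. The fallback removes the 2-methyl group from the dienophile, so that the ester sits endo in the trans-fused transition state, and introduces the C4 methyl group afterwards. It sets out from aldehyde 11. Wittig reaction with methyl (triphenylphosphoranylidene)acetate gives the (E)-enoate F1. The conditions of step 6 give, through boron ketene acetal F2, the acid F3. The sequence of step 7 gives, through acid chloride F4, ketene F5 and magnesium dienolate F6, the silyl dienol ether F7. Heating as in step 8 gives the trans-fused adduct F8, which has hydrogen at C4. LiN(i-Pr)2 in THF at −78 °C forms the lithium ester enolate F9, and MeI alkylates it from the face opposite the axial angular methyl group, which puts the ester axial. The fallback comes back to the route at 22, which is desilylated to 23 as in step 8.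

Second: step 7. Dehydrochlorination of a dialkyl-substituted acid chloride is slow, and the ketene can add to the side-chain diene in a [2+2] reaction. The fallback makes the enol ether by soft enolisation of the vinyl ketone at low temperature. It sets out from acid 15. Carbodiimide coupling with N,O-dimethylhydroxylamine gives the Weinreb amide F10. Vinylmagnesium bromide at −40 °C and a quench at −78 °C give the vinyl ketone F11, which is kept below −20 °C because above that it cycloadds to its own side-chain diene. It is treated at once with 17 and Et3N at −78 °C; only the C10 side can enolise, and the fallback comes back to the route at 21.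

Third: step 6. Enolisation must be selective for the propanoate, the rearrangement is slow, and the selectivity on a 2-substituted (Z)-allyl ester is untested. The fallback is a racemic rearrangement followed by resolution. It sets out from 13. Cy2BOTf and Et3N give the achiral boron ketene acetal F12, which rearranges to 15 and its mirror image F13 in equal amounts. The 1-phenylethylammonium salt F14 of 15, where the amine enantiomer is chosen to make this the less soluble salt, is crystallised and acidified, and the fallback comes back to the route at 15.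

**Further compounds**

F1 | step 8 | methyl (2E,6Z,9E)-10-methyl-6-[(propanoyloxy)methyl]dodeca-2,6,9,11-tetraenoate | CCC(=O)OC/C(CC/C=C/C(=O)OC)=C\C/C=C(C)/C=C
F2 | step 8 | boron ketene acetal of F1 bearing the (4R,5R)-diazaborolidin-2-yl group of 14 | C/C=C(/OB1N(S(=O)(=O)c2cc(cc(c2)C(F)(F)F)C(F)(F)F)[C@H](c2ccccc2)[C@@H](c2ccccc2)N1S(=O)(=O)c1cc(cc(c1)C(F)(F)F)C(F)(F)F)OC/C(CC/C=C/C(=O)OC)=C\C/C=C(C)/C=C
F3 | step 8 | (2S,3S,5E)-3-[(5E)-7-methoxy-7-oxohepta-1,5-dien-2-yl]-2,6-dimethylocta-5,7-dienoic acid | C=C/C(C)=C/C[C@@H]([C@H](C)C(=O)O)C(=C)CC/C=C/C(=O)OC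
F4 | step 8 | acid chloride of F3 | C=C/C(C)=C/C[C@@H]([C@H](C)C(Cl)=O)C(=C)CC/C=C/C(=O)OC
F5 | step 8 | methyl (2E,7R)-8-methyl-6-methylidene-7-[(2E)-3-methylpenta-2,4-dien-1-yl]-9-oxonona-2,8-dienoate (ketene) | C=C/C(C)=C/C[C@@H](C(C)=C=O)C(=C)CC/C=C/C(=O)OC
F6 | step 8 | bromomagnesium dienolate, 2-demethyl analogue of 20 with an (E)-enoate | C=C/C(C)=C/C[C@@H](C(\C)=C(/O[Mg]Br)C=C)C(=C)CC/C=C/C(=O)OC
F7 | step 8 | methyl (2E,7R,8Z)-9-{[tert-butyl(dimethyl)silyl]oxy}-8-methyl-6-methylidene-7-[(2E)-3-methylpenta-2,4-dien-1-yl]undeca-2,8,10-trienoate | C=C/C(C)=C/C[C@@H](C(\C)=C(/O[Si](C)(C)C(C)(C)C)C=C)C(=C)CC/C=C/C(=O)OC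
F8 | step 8 | methyl (1S,4aR,5R,8aR)-4-{[tert-butyl(dimethyl)silyl]oxy}-4a-methyl-6-methylidene-5-[(2E)-3-methylpenta-2,4-dien-1-yl]-1,2,4a,5,6,7,8,8a-octahydronaphthalene-1-carboxylate (1-demethyl analogue of 22, ester equatorial) | C=C/C(C)=C/C[C@@H]1C(=C)CC[C@H]2[C@@]1(C)C(O[Si](C)(C)C(C)(C)C)=CC[C@@H]2C(=O)OC
F9 | step 8 | lithium ester enolate of F8 | C=C/C(C)=C/C[C@@H]1C(=C)CC[C@H]2[C@@]1(C)C(O[Si](C)(C)C(C)(C)C)=CCC2=C(O[Li])OC
F10 | step 7 | N-methoxy-N-methyl amide of 15 | C=C/C(C)=C/C[C@@H]([C@H](C)C(=O)N(C)OC)C(=C)CC/C=C(/C)C(=O)OC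
F11 | step 7 | methyl (2Z,7S,8S)-2,8-dimethyl-6-methylidene-7-[(2E)-3-methylpenta-2,4-dien-1-yl]-9-oxoundeca-2,10-dienoate (vinyl ketone) | C=C/C(C)=C/C[C@@H]([C@H](C)C(=O)C=C)C(=C)CC/C=C(/C)C(=O)OC
F12 | step 6 | dicyclohexylboron ketene acetal of 13 | C/C=C(/OB(C1CCCCC1)C1CCCCC1)OC/C(CC/C=C(/C)C(=O)OC)=C\C/C=C(C)/C=C
F13 | step 6 | (2R,3R,5E)-3-[(5Z)-7-methoxy-6-methyl-7-oxohepta-1,5-dien-2-yl]-2,6-dimethylocta-5,7-dienoic acid (mirror image of 15) | C=C/C(C)=C/C[C@H]([C@@H](C)C(=O)O)C(=C)CC/C=C(/C)C(=O)OC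
F14 | step 6 | 1-phenylethanaminium salt of 15 (configuration of the amine not encoded in the SMILES) | C=C/C(C)=C/C[C@@H]([C@H](C)C(=O)[O-])C(=C)CC/C=C(/C)C(=O)OC.CC([NH3+])c1ccccc1
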